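The flavonol is disconnected at C4–C4a. Ring C is closed last by an intramolecular Friedel–Crafts acylation: the activated carboxyl of a 3-aryloxy-2-alkoxyacrylic acid attacks C4a, the ring A carbon ortho to O1, which the 1,3,5-trioxygenated ring A makes strongly nucleophilic and which symmetry makes unique. One operation thus forms the γ-pyrone and fixes the whole substitution pattern. The precursor is the (E)-acid 18, which carries the complete ring B (2'-prenyl, dimethylchromene, protected 5'-OH) on the future C2, the ring A ether on O1 and a protected O3. Allyl ethers on ring A and MOM ethers on O3/O5' are used so that only O7 can later be prenylated for the Claisen shift to C8.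

Key step: step 13

Remark (assumption): 16–19 may form as E/Z mixtures; the (E) form of 17–19 is drawn because it is the one that cyclises, and the push–pull alkene is expected to equilibrate once the acid is activated in step 13.

Abbreviation: ArB = 8-(methoxymethoxy)-2,2-dimethyl-5-(3-methylbut-2-en-1-yl)-2H-chromen-6-yl (ring B with its prenyl group, fused dimethylpyran and MOM-protected 5'-oxygen). MOMCl = chloromethyl methyl ether.

Step 1
Reactants: 1 phloroglucinol; 2 allyl bromide
Product: 3 3,5-bis(allyloxy)phenol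
Conditions: 2 (2 equiv), K2CO3, DMF, 20 °C; chromatography
Reagents that add atoms: none
Why: Williamson etherification of the symmetric triphenol with two equivalents of allyl bromide should give the bis-ether as the main part of a statistical mixture, separable from mono- and tri-ether, with one hydroxyl left free for the later vinyl ether formation.

Step 2
Reactants: 4 methyl glycolate
Product: 5 methyl 2-(methoxymethoxy)acetate
Conditions: MOMCl, i-Pr2NEt, CH2Cl2, 0 °C to 20 °C
Reagents that add atoms: chloromethyl methyl ether, COCCl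
Why: Alkylation of the primary alcohol with MOMCl under amine base is a standard acetal protection and leaves the ester untouched.

Step 3
Reactants: 6 2-bromo-4,5-dimethoxybenzaldehyde
Product: 7 2-bromo-4,5-dihydroxybenzaldehyde
Conditions: BBr3, CH2Cl2, −78 °C to 20 °C; H2O
Reagents that add atoms: none
Why: BBr3 cleaves both aryl methyl ethers by Lewis acid complexation and bromide attack at methyl, while the aryl aldehyde and aryl bromide are inert.

Step 4
Reactants: 7 2-bromo-4,5-dihydroxybenzaldehyde
Product: 8 2-bromo-4-hydroxy-5-(methoxymethoxy)benzaldehyde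
Conditions: NaH (2.2 equiv), DMF, 0 °C; MOMCl (1.0 equiv), 0 °C to 20 °C
Reagents that add atoms: chloromethyl methyl ether, COCCl
Why: In the dianion the O5 oxide, meta to the formyl group, is not delocalised into the aldehyde and is the more nucleophilic site, so one equivalent of MOMCl should alkylate O5 (dianion-controlled monoalkylation of a catechol aldehyde) and leave the para-conjugated O4 free.

Step 5
Reactants: 8 2-bromo-4-hydroxy-5-(methoxymethoxy)benzaldehyde; 9 3-chloro-3-methylbut-1-yne
Product: 10 2-bromo-5-(methoxymethoxy)-4-[(2-methylbut-3-yn-2-yl)oxy]benzaldehyde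
Conditions: K2CO3, KI, CuI (cat.), acetone, 60 °C
Reagents that add atoms: none
Why: Copper-assisted etherification of the one remaining, acidic phenol with the tertiary propargylic chloride is the standard entry to aryl 1,1-dimethylpropargyl ethers.

Step 6
Reactants: 10 2-bromo-5-(methoxymethoxy)-4-[(2-methylbut-3-yn-2-yl)oxy]benzaldehyde
Product: 11 5-bromo-8-(methoxymethoxy)-2,2-dimethyl-2H-chromene-6-carbaldehyde
Conditions: PhNEt2, 185 °C
Reagents that add atoms: none
Why: The thermal aryl propargyl ether Claisen rearrangement, followed by 1,5-hydrogen shift and oxa-6π electrocyclisation, builds the 2,2-dimethyl-2H-chromene, and only C3 is open to the [3,3] shift because the other ortho carbon carries the MOM ether.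

Step 7
Reactants: 11 5-bromo-8-(methoxymethoxy)-2,2-dimethyl-2H-chromene-6-carbaldehyde; 12 tributyl(3-methylbut-2-en-1-yl)stannane
Product: 13 8-(methoxymethoxy)-2,2-dimethyl-5-(3-methylbut-2-en-1-yl)-2H-chromene-6-carbaldehyde (ArB–CHO)
Conditions: Pd(PPh3)4 (cat.), CsF, DMF, 90 °C
Reagents that add atoms: none
Why: Stille coupling of the formyl-activated aryl bromide with the prenylstannane should give the linear prenyl group, since reductive elimination occurs at the unsubstituted allyl terminus, and aldehyde, MOM ether and chromene are tolerated.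

Step 8
Reactants: 5 methyl 2-(methoxymethoxy)acetate; 13 ArB–CHO
Product: 14 methyl 3-hydroxy-2-(methoxymethoxy)-3-ArB-propanoate (racemic mixture of syn and anti diastereomers)
Conditions: LiN(i-Pr)2, THF, −78 °C; then 13; NH4Cl (aq)
Reagents that add atoms: none
Why: Aldol addition of the lithium enolate of the glycolate ester to the non-enolisable aryl aldehyde gives the β-hydroxy ester; its two stereocentres form unselectively, which is irrelevant because both are erased in steps 9 and 10.

Step 9
Reactants: 14 methyl 3-hydroxy-2-(methoxymethoxy)-3-ArB-propanoate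
Product: 15 methyl 2-(methoxymethoxy)-3-oxo-3-ArB-propanoate (racemic)
Conditions: DMP, NaHCO3, CH2Cl2, 0 °C to 20 °C
Reagents that add atoms: none
Why: Buffered Dess–Martin oxidation converts the benzylic secondary alcohol into the ketone without touching alkenes or acetals.

Step 10
Reactants: 15 methyl 2-(methoxymethoxy)-3-oxo-3-ArB-propanoate
Product: 16 methyl 2-(methoxymethoxy)-3-(tosyloxy)-3-ArB-prop-2-enoate (E/Z mixture)
Conditions: TsCl, N-methylimidazole, Et3N, CH2Cl2, 0 °C
Reagents that add atoms: p-toluenesulfonyl chloride, Cc1ccc(cc1)S(=O)(=O)Cl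
Why: O-Sulfonylation of the enol of an α-substituted β-keto ester under N-methylimidazole/Et3N activation is an established route to fully substituted enol tosylates.

Step 11
Reactants: 16 methyl 2-(methoxymethoxy)-3-(tosyloxy)-3-ArB-prop-2-enoate; 3 3,5-bis(allyloxy)phenol
Product: 17 methyl (E)-3-[3,5-bis(allyloxy)phenoxy]-2-(methoxymethoxy)-3-ArB-prop-2-enoate (may contain the Z isomer)
Conditions: Cs2CO3, DMF, 50 °C
Reagents that add atoms: none
Why: Addition–elimination (nucleophilic vinylic substitution) of the phenoxide at the β-carbon of the β-tosyloxy acrylate replaces tosylate by the aryloxy group and so joins ring A to the future C2 through O1.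

Step 12
Reactants: 17 methyl (E)-3-[3,5-bis(allyloxy)phenoxy]-2-(methoxymethoxy)-3-ArB-prop-2-enoate
Product: 18 (E)-3-[3,5-bis(allyloxy)phenoxy]-2-(methoxymethoxy)-3-ArB-prop-2-enoic acid
Conditions: LiOH, THF/MeOH/H2O, 40 °C; then dilute HCl to pH 4, 0 °C
Reagents that add atoms: lithium hydroxide, [Li+].[OH-]
Why: Saponification of the methyl ester leaves MOM, allyl and aryl vinyl ethers intact, and cold acidification to pH 4 spares the enol acetal.

Step 13
Reactants: 18 (E)-3-[3,5-bis(allyloxy)phenoxy]-2-(methoxymethoxy)-3-ArB-prop-2-enoic acid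
Product: 20 5,7-bis(allyloxy)-3-(methoxymethoxy)-2-ArB-4H-chromen-4-one, via acid chloride 19 (not isolated)
Conditions: Me2C=C(Cl)NMe2, CH2Cl2, 0 °C; then AgOSO2CF3, 2,6-di-tert-butyl-4-methylpyridine, −40 °C to 0 °C
Reagents that add atoms: none
Why: The α-chloroenamine turns the acid into acid chloride 19 under neutral conditions, AgOSO2CF3 abstracts chloride to give an acylium ion delocalised over the push–pull alkene, this electrophile attacks the ring A carbon ortho to the vinyl ether oxygen, and the hindered pyridine removes the proton to rearomatise ring A. The closest known reaction type is the classical Friedel–Crafts cyclisation of β-aryloxyacrylic (β-aryloxycinnamic) acids to chromones and flavones. Ring C, the only ring formed, closes in a 6-exo sense at the acyl carbon by electrophilic aromatic substitution and forms C4–C4a; no stereocentre is created. Site selectivity between the two ortho carbons of the aryloxy ring is not an issue, because the 3,5-bis(allyloxy)phenyl unit is symmetric and each of these carbons is activated by three oxygen substituents. Selectivity for ring A over ring B (attack at C6' would give an indenone) rests on the far higher nucleophilicity of the phloroglucinol-type ring and on single-bond character in the delocalised cation, which lets E and Z forms interconvert so that material funnels through the isomer with acyl and aryloxy groups cis. The acid-free, buffered conditions are chosen so that MOM acetals, allyl ethers, the prenyl group and the chromene survive.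

Step 14
Reactants: 20 5,7-bis(allyloxy)-3-(methoxymethoxy)-2-ArB-4H-chromen-4-one
Product: 21 5,7-dihydroxy-3-(methoxymethoxy)-2-ArB-4H-chromen-4-one
Conditions: Pd(PPh3)4 (cat.), morpholine, THF, 20 °C
Reagents that add atoms: none
Why: Zerovalent palladium ionises the two aryl allyl ethers to π-allyl complexes that morpholine intercepts (Tsuji–Trost deallylation), which frees O5 and O7 while the MOM ethers on O3 and O5' stay.

Step 15
Reactants: 21 5,7-dihydroxy-3-(methoxymethoxy)-2-ArB-4H-chromen-4-one; 22 prenyl bromide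
Product: 23 5-hydroxy-3-(methoxymethoxy)-7-[(3-methylbut-2-en-1-yl)oxy]-2-ArB-4H-chromen-4-one
Conditions: 22 (1.1 equiv), K2CO3, acetone, 40 °C
Reagents that add atoms: none
Why: The 7-hydroxyl is the only acidic, non-chelated phenol (the 5-OH is hydrogen-bonded to the C4 carbonyl), so Williamson alkylation with one equivalent of prenyl bromide should occur at O7 alone.

Step 16
Reactants: 23 5-hydroxy-3-(methoxymethoxy)-7-[(3-methylbut-2-en-1-yl)oxy]-2-ArB-4H-chromen-4-one
Product: 24 5,7-dihydroxy-3-(methoxymethoxy)-8-(2-methylbut-3-en-2-yl)-2-ArB-4H-chromen-4-one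
Conditions: PhNEt2, 190 °C (microwave), argon
Reagents that add atoms: none
Why: The aromatic Claisen rearrangement transfers the prenyl unit with allylic inversion to an ortho carbon and so gives the 1,1-dimethylallyl group; C8 is the position generally favoured for 7-allyloxy- and 7-prenyloxy-5-hydroxyflavones, with C6 migration as the expected minor pathway.

Step 17
Reactants: 24 5,7-dihydroxy-3-(methoxymethoxy)-8-(2-methylbut-3-en-2-yl)-2-ArB-4H-chromen-4-one
Product: 25 broussoflavonol D
Conditions: HCl (1 M), MeOH/THF, 45 °C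
Reagents that add atoms: none
Why: Acid-catalysed methanolysis of the two MOM acetals releases 3-OH and 5'-OH under conditions that prenylated and chromene-bearing flavonoids normally tolerate.

Compound list
1 | phloroglucinol (benzene-1,3,5-triol) | Oc1cc(O)cc(O)c1 | starting material
2 | allyl bromide | C=CCBr | starting material
3 | 3,5-bis(allyloxy)phenol | Oc1cc(OCC=C)cc(OCC=C)c1 | intermediate
4 | methyl glycolate | COC(=O)CO | starting material
5 | methyl 2-(methoxymethoxy)acetate | COCOCC(=O)OC | intermediate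
6 | 2-bromo-4,5-dimethoxybenzaldehyde | COc1cc(Br)c(C=O)cc1OC | starting material
7 | 2-bromo-4,5-dihydroxybenzaldehyde | O=Cc1cc(O)c(O)cc1Br | intermediate
8 | 2-bromo-4-hydroxy-5-(methoxymethoxy)benzaldehyde | COCOc1cc(C=O)c(Br)cc1O | intermediate
9 | 3-chloro-3-methylbut-1-yne | C#CC(C)(C)Cl | starting material
10 | 2-bromo-5-(methoxymethoxy)-4-[(2-methylbut-3-yn-2-yl)oxy]benzaldehyde | COCOc1cc(C=O)c(Br)cc1OC(C)(C)C#C | intermediate
11 | 5-bromo-8-(methoxymethoxy)-2,2-dimethyl-2H-chromene-6-carbaldehyde | COCOc1cc(C=O)c(Br)c2C=CC(C)(C)Oc12 | intermediate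
12 | tributyl(3-methylbut-2-en-1-yl)stannane | CCCC[Sn](CCCC)(CCCC)CC=C(C)C | starting material
13 | 8-(methoxymethoxy)-2,2-dimethyl-5-(3-methylbut-2-en-1-yl)-2H-chromene-6-carbaldehyde (ArB–CHO) | COCOc1cc(C=O)c(CC=C(C)C)c2C=CC(C)(C)Oc12 | intermediate
14 | methyl 3-hydroxy-2-(methoxymethoxy)-3-ArB-propanoate, racemic mixture of diastereomers | COCOc1cc(C(O)C(OCOC)C(=O)OC)c(CC=C(C)C)c2C=CC(C)(C)Oc12 | intermediate
15 | methyl 2-(methoxymethoxy)-3-oxo-3-ArB-propanoate, racemic | COCOc1cc(C(=O)C(OCOC)C(=O)OC)c(CC=C(C)C)c2C=CC(C)(C)Oc12 | intermediate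
16 | methyl 2-(methoxymethoxy)-3-(tosyloxy)-3-ArB-prop-2-enoate, E/Z mixture | COCOc1cc(C(OS(=O)(=O)c3ccc(C)cc3)=C(OCOC)C(=O)OC)c(CC=C(C)C)c2C=CC(C)(C)Oc12 | intermediate
17 | methyl (E)-3-[3,5-bis(allyloxy)phenoxy]-2-(methoxymethoxy)-3-ArB-prop-2-enoate | C=CCOc1cc(OCC=C)cc(c1)O/C(c2cc(OCOC)c3OC(C)(C)C=Cc3c2CC=C(C)C)=C(\C(=O)OC)OCOC | intermediate
18 | (E)-3-[3,5-bis(allyloxy)phenoxy]-2-(methoxymethoxy)-3-ArB-prop-2-enoic acid (aryloxy and carboxyl groups cis) | C=CCOc1cc(OCC=C)cc(c1)O/C(c2cc(OCOC)c3OC(C)(C)C=Cc3c2CC=C(C)C)=C(\C(=O)O)OCOC | intermediate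
19 | (E)-3-[3,5-bis(allyloxy)phenoxy]-2-(methoxymethoxy)-3-ArB-prop-2-enoyl chloride (not isolated) | C=CCOc1cc(OCC=C)cc(c1)O/C(c2cc(OCOC)c3OC(C)(C)C=Cc3c2CC=C(C)C)=C(\C(=O)Cl)OCOC | intermediate
20 | 5,7-bis(allyloxy)-3-(methoxymethoxy)-2-ArB-4H-chromen-4-one | C=CCOc1cc(OCC=C)c2c(=O)c(OCOC)c(-c3cc(OCOC)c4OC(C)(C)C=Cc4c3CC=C(C)C)oc2c1 | intermediate
21 | 5,7-dihydroxy-3-(methoxymethoxy)-2-ArB-4H-chromen-4-one | Oc1cc(O)c2c(=O)c(OCOC)c(-c3cc(OCOC)c4OC(C)(C)C=Cc4c3CC=C(C)C)oc2c1 | intermediate
22 | prenyl bromide (1-bromo-3-methylbut-2-ene) | CC(C)=CCBr | starting material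
23 | 5-hydroxy-3-(methoxymethoxy)-7-[(3-methylbut-2-en-1-yl)oxy]-2-ArB-4H-chromen-4-one | CC(C)=CCOc1cc(O)c2c(=O)c(OCOC)c(-c3cc(OCOC)c4OC(C)(C)C=Cc4c3CC=C(C)C)oc2c1 | intermediate
24 | 5,7-dihydroxy-3-(methoxymethoxy)-8-(2-methylbut-3-en-2-yl)-2-ArB-4H-chromen-4-one | C=CC(C)(C)c1c(O)cc(O)c2c(=O)c(OCOC)c(-c3cc(OCOC)c4OC(C)(C)C=Cc4c3CC=C(C)C)oc12 | intermediate
25 | broussoflavonol D, 3,5,7-trihydroxy-2-[8-hydroxy-2,2-dimethyl-5-(3-methylbut-2-en-1-yl)-2H-chromen-6-yl]-8-(2-methylbut-3-en-2-yl)-4H-chromen-4-one (no stereocentre) | C=CC(C)(C)c1c(O)cc(O)c2c(=O)c(O)c(-c3cc(O)c4c(c3CC=C(C)C)C=CC(C)(C)O4)oc12 | target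

Total step count: 17. Longest linear sequence: 15 steps (steps 3 to 17, from 6).

Steps most likely to fail

1. Step 13 (closure of ring C). The acylium ion may be captured by ring B at C6' to give an indenone, the alkene may fail to reach the geometry with acyl and aryloxy groups cis, or the silver salt may strip the MOM acetals or attack the chromene. Fallback (chalcone route): it sets out from aldehyde 13. Commercial 2',4',6'-trihydroxyacetophenone would be bis-allylated with 2 (K2CO3, acetone), the chelated hydroxyl staying free, to give 1-[2-hydroxy-4,6-bis(allyloxy)phenyl]ethanone F1. Claisen–Schmidt condensation of this ketone with 13 (KOH, EtOH) should give the (E)-chalcone F2. Algar–Flynn–Oyamada oxidation (H2O2, NaOH, MeOH, 0 °C) should then give 5,7-bis(allyloxy)-3-hydroxy-2-ArB-4H-chromen-4-one F3, with aurone formation as the known competing path. MOM protection of the 3-hydroxyl (MOMCl, i-Pr2NEt) comes back to the route at 20.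

2. Step 11 (vinyl ether formation). The phenoxide may attack sulfur and transfer the sulfonyl group, which would regenerate the enolate, or it may fail to add to the hindered, donor-substituted β-carbon. Fallback (α-keto ester route): it sets out from aldehyde 13. Darzens condensation with methyl dichloroacetate (NaOMe, MeOH/Et2O, 0 °C) should give methyl 2-chloro-3-ArB-oxirane-2-carboxylate F4, which is expected to rearrange on warming to methyl 3-chloro-2-oxo-3-ArB-propanoate F5. Displacement of the benzylic chloride by phenol 3 (K2CO3, acetone) should give methyl 3-[3,5-bis(allyloxy)phenoxy]-2-oxo-3-ArB-propanoate F6. O-Alkylation of its enolate with MOMCl (NaH, THF, 0 °C) comes back to the route at 17.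

3. Step 16 (Claisen rearrangement). The prenyl unit may migrate to C6 in place of C8, and at 190 °C the 1,1-dimethylallyl phenol may undergo the abnormal Claisen isomerisation or close onto the 7-OH. Fallback (rearrangement moved to the symmetric ring A building block): it sets out from phloroglucinol 1 and enol tosylate 16 and comes back to the route at the target 25.
- Bis-protection of 1 (MOMCl, i-Pr2NEt, statistical) should give 3,5-bis(methoxymethoxy)phenol F7.
- Alkylation with 22 (K2CO3, acetone) should give 1,3-bis(methoxymethoxy)-5-[(3-methylbut-2-en-1-yl)oxy]benzene F8.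
- Claisen rearrangement (PhNEt2, 180 °C), which can only reach two equivalent ortho carbons, should give 3,5-bis(methoxymethoxy)-2-(2-methylbut-3-en-2-yl)phenol F9.
- Addition–elimination of this phenol to 16 (Cs2CO3, DMF) should give the methyl ester F10, and saponification (LiOH) the acid F11.
- Activation as in step 13 should give the acid chloride F12 and, with only one ortho carbon free, ring closure to 3,5,7-tris(methoxymethoxy)-8-(2-methylbut-3-en-2-yl)-2-ArB-4H-chromen-4-one F13.
- HCl in MeOH then removes all four MOM groups to give 25.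

Further compounds
F1 | step 13 | 1-[2-hydroxy-4,6-bis(allyloxy)phenyl]ethanone | CC(=O)c1c(O)cc(OCC=C)cc1OCC=C
F2 | step 13 | (E)-1-[2-hydroxy-4,6-bis(allyloxy)phenyl]-3-ArB-prop-2-en-1-one | C=CCOc1cc(O)c(C(=O)/C=C/c2cc(OCOC)c3OC(C)(C)C=Cc3c2CC=C(C)C)c(OCC=C)c1
F3 | step 13 | 5,7-bis(allyloxy)-3-hydroxy-2-ArB-4H-chromen-4-one | C=CCOc1cc(OCC=C)c2c(=O)c(O)c(-c3cc(OCOC)c4OC(C)(C)C=Cc4c3CC=C(C)C)oc2c1
F4 | step 11 | methyl 2-chloro-3-ArB-oxirane-2-carboxylate (racemic, not isolated) | COC(=O)C1(Cl)OC1c1cc(OCOC)c2OC(C)(C)C=Cc2c1CC=C(C)C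
F5 | step 11 | methyl 3-chloro-2-oxo-3-ArB-propanoate (racemic) | COC(=O)C(=O)C(Cl)c1cc(OCOC)c2OC(C)(C)C=Cc2c1CC=C(C)C
F6 | step 11 | methyl 3-[3,5-bis(allyloxy)phenoxy]-2-oxo-3-ArB-propanoate (racemic, in equilibrium with its enol) | COC(=O)C(=O)C(Oc1cc(OCC=C)cc(OCC=C)c1)c1cc(OCOC)c2OC(C)(C)C=Cc2c1CC=C(C)C
F7 | step 16 | 3,5-bis(methoxymethoxy)phenol | COCOc1cc(O)cc(OCOC)c1
F8 | step 16 | 1,3-bis(methoxymethoxy)-5-[(3-methylbut-2-en-1-yl)oxy]benzene | COCOc1cc(OCC=C(C)C)cc(OCOC)c1
F9 | step 16 | 3,5-bis(methoxymethoxy)-2-(2-methylbut-3-en-2-yl)phenol | COCOc1cc(O)c(C(C)(C)C=C)c(OCOC)c1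
F10 | step 16 | methyl (E)-3-[3,5-bis(methoxymethoxy)-2-(2-methylbut-3-en-2-yl)phenoxy]-2-(methoxymethoxy)-3-ArB-prop-2-enoate | COCOc1cc(O/C(c2cc(OCOC)c3OC(C)(C)C=Cc3c2CC=C(C)C)=C(\C(=O)OC)OCOC)c(C(C)(C)C=C)c(OCOC)c1
F11 | step 16 | (E)-3-[3,5-bis(methoxymethoxy)-2-(2-methylbut-3-en-2-yl)phenoxy]-2-(methoxymethoxy)-3-ArB-prop-2-enoic acid | COCOc1cc(O/C(c2cc(OCOC)c3OC(C)(C)C=Cc3c2CC=C(C)C)=C(\C(=O)O)OCOC)c(C(C)(C)C=C)c(OCOC)c1
F12 | step 16 | (E)-3-[3,5-bis(methoxymethoxy)-2-(2-methylbut-3-en-2-yl)phenoxy]-2-(methoxymethoxy)-3-ArB-prop-2-enoyl chloride (not isolated) | COCOc1cc(O/C(c2cc(OCOC)c3OC(C)(C)C=Cc3c2CC=C(C)C)=C(\C(=O)Cl)OCOC)c(C(C)(C)C=C)c(OCOC)c1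
F13 | step 16 | 3,5,7-tris(methoxymethoxy)-8-(2-methylbut-3-en-2-yl)-2-ArB-4H-chromen-4-one | C=CC(C)(C)c1c(OCOC)cc(OCOC)c2c(=O)c(OCOC)c(-c3cc(OCOC)c4OC(C)(C)C=Cc4c3CC=C(C)C)oc12
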